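**Assumption:** Xanthogalenol has no stereocenters. The only stereochemical element is the E-enone, so "single enantiomer" does not apply. I take p-coumaric acid as the commercial (E)-isomer.

## Retrosynthetic overview
- Xanthogalenol comes from a fully O-protected chalcone: the 4-OH is a MOM ether and the 2',4',6'-oxygens are OMe. One BCl3 step removes the MOM group and cleaves only the two carbonyl-chelated ortho methyl ethers (2' and 6'), leaving the 4'-OMe.
- The aryl–C(=O) bond is made by directed ortho-lithiation of 2-prenyl-1,3,5-trimethoxybenzene, followed by addition to an (E)-cinnamoyl Weinreb amide. This replaces the usual Claisen–Schmidt aldol, and the E-enone geometry is carried in from p-coumaric acid.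
- The 2-prenyl arene comes from 1,3,5-trimethoxybenzene by lithiation and Cu-catalysed prenylation. Because the arene is symmetric, the prenyl position and the later acylation position are unambiguous.
- No ring is constructed. The benzene core is purchased, so the route is a sequence of C–C bond formations on a pre-formed aromatic ring.

## Route

**Step 1**
Reactants: 1 (1,3,5-trimethoxybenzene); 2 (prenyl bromide, 1-bromo-3-methyl-2-butene)
Product: 3 (2-prenyl-1,3,5-trimethoxybenzene)
Conditions: n-BuLi, THF, 0 °C → rt, 3 h; then CuI (10 mol %), add 2, −78 °C → rt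
Reagents that add atoms: prenyl bromide, CC(C)=CCBr
Why: Lithiation of 1 occurs between two OMe groups (directed ortho-metalation). Cu(I)-catalysed SN2 alkylation of the aryllithium gives the linear prenyl group over the SN2' reverse-prenyl isomer. No stereocenter is formed.

**Step 2**
Reactants: 4 (p-coumaric acid, (E)-4-hydroxycinnamic acid)
Product: 5 ((E)-3-(4-hydroxyphenyl)-N-methoxy-N-methylacrylamide)
Conditions: MeNH(OMe)·HCl, EDCI·HCl, HOBt, iPr2NEt, DMF, rt, 12 h
Reagents that add atoms: N,O-dimethylhydroxylamine hydrochloride, CNOC.Cl
Why: Carbodiimide amide coupling (Weinreb amide formation). The E-alkene is untouched.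

**Step 3**
Reactants: 5
Product: 6 ((E)-N-methoxy-N-methyl-3-[4-(methoxymethoxy)phenyl]acrylamide)
Conditions: MOMCl, iPr2NEt, CH2Cl2, 0 °C → rt, 3 h
Reagents that add atoms: chloromethyl methyl ether, ClCOC
Why: Williamson-type MOM protection removes the acidic phenol, so it does not quench the aryllithium in step 4.

**Step 4**
Reactants: 3 (2-prenyl-1,3,5-trimethoxybenzene); 6 (Weinreb amide)
Product: 7 ((E)-1-(2,4,6-trimethoxy-3-prenylphenyl)-3-[4-(MOMO)phenyl]prop-2-en-1-one)
Conditions: (i) 3, n-BuLi (1.2 equiv), THF, 0 °C, 2 h; (ii) 6 (1.0 equiv), −78 → 0 °C, 2 h; NH4Cl quench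
Reagents that add atoms: none (compound 6 is the numbered reactant)
Why: Directed ortho-metalation at C4, between two OMe groups, with acylation by a Weinreb amide. The stable chelated tetrahedral intermediate prevents over-addition and gives the enone on workup, with the E geometry retained.

**Step 5**
Reactants: 7
Product: 8 (xanthogalenol)
Conditions: BCl3 (5 equiv), CH2Cl2, −78 °C → 0 °C, 1.5 h; quench with MeOH at −78 °C
Reagents that add atoms: none
Why: **Proposed new method:** BCl3 chelates the ketone oxygen and delivers Cl⁻ to the adjacent methyl of a carbonyl-flanked OMe, giving ArO–BCl2. The 2'-OMe is cleaved first, and the second ortho OMe (6') follows through the same carbonyl chelation. The para 4'-OMe cannot chelate and survives at ≤0 °C. BCl3 also cleaves the MOM acetal, and the MeOH quench destroys MOMCl as CH2(OMe)2. The closest known reaction is BCl3 mono-demethylation of 2,4,6-trimethoxyaryl ketones to 2-hydroxy-4,6-dimethoxyaryl ketones. This step extends it to two ortho cleavages in the presence of a prenyl group and an enone, and no stereocenter is affected.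

## Compound list
1 | 1,3,5-trimethoxybenzene | COc1cc(OC)cc(OC)c1 | starting material
2 | prenyl bromide | CC(C)=CCBr | starting material
3 | 2-prenyl-1,3,5-trimethoxybenzene | COc1cc(OC)c(CC=C(C)C)c(OC)c1 | intermediate
4 | p-coumaric acid | OC(=O)/C=C/c1ccc(O)cc1 | starting material
5 | (E)-3-(4-hydroxyphenyl)-N-methoxy-N-methylacrylamide | CON(C)C(=O)/C=C/c1ccc(O)cc1 | intermediate
6 | (E)-N-methoxy-N-methyl-3-[4-(methoxymethoxy)phenyl]acrylamide | CON(C)C(=O)/C=C/c1ccc(OCOC)cc1 | intermediate
7 | (E)-1-(2,4,6-trimethoxy-3-(3-methylbut-2-enyl)phenyl)-3-[4-(methoxymethoxy)phenyl]prop-2-en-1-one | COc1cc(OC)c(CC=C(C)C)c(OC)c1C(=O)/C=C/c1ccc(OCOC)cc1 | intermediate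
8 | xanthogalenol | COc1cc(O)c(C(=O)/C=C/c2ccc(O)cc2)c(O)c1CC=C(C)C | target

## Totals
- Total steps: 5.
- Longest linear sequence: 4 (4 → 5 → 6 → 7 → 8). The other branch, 1 → 3 → 7 → 8, is 3 steps.

## Three steps most likely to fail
1. **Step 5 (BCl3 demethylation).**
   - Risks: the second ortho cleavage may be sluggish, the 4'-OMe may be cleaved, the prenyl/2'-OH may cyclise to a chroman, or the 2'-OH chalcone may close to a flavanone.
   - Fallback: abandon the permethylated-arene strategy and use the aldol route. Start from commercial phloroacetophenone, make the 4'-OMe ether selectively (MeI, K2CO3), C-prenylate at C3', protect as bis-MOM, do Claisen–Schmidt with 4-MOMO-benzaldehyde, and remove the MOM groups with HCl/MeOH.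
2. **Step 4 (lithiation of 3 and acylation).**
   - Risks: lithiation of the doubly benzylic/allylic prenyl CH2 instead of the ring, conjugate rather than 1,2-addition to the cinnamoyl amide, and steric hindrance.
   - Fallback: replace deprotonation with halogen–metal exchange. Brominate 3 with NBS at C4, do Br/Li exchange at −78 °C, and then acylate. Alternatively, acylate unsubstituted 1 first (Friedel–Crafts with a cinnamoyl chloride) and install the prenyl group afterwards by Fe-catalysed cross-coupling.
3. **Step 1 (lithiation and prenylation of 1).**
   - Risks: SN2' reverse-prenyl product and over-alkylation.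
   - Fallback: brominate 1 with NBS to give 2-bromo-1,3,5-trimethoxybenzene, then Pd- or Fe-catalysed cross-coupling with prenylmagnesium chloride or prenyl-Bpin (Suzuki), which avoids the organolithium alkylation.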